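Hold 50.0 s, the mean life of Z at 80 °C, against the 80 s of the run.

    Q → G (k1 = 0.070 s⁻¹, Ea1 = 90.0 kJ mol⁻¹)
    G → Z (k2 = 0.80 s⁻¹, Ea2 = 74.0 kJ mol⁻¹)
    Z → L (k3 = 0.020 s⁻¹, Ea3 = 97.0 kJ mol⁻¹)
    Q + L → Q.L (k4 = 0.60 M⁻¹ s⁻¹, Ea4 = 74.0 kJ mol⁻¹)
    L ⇌ X (K5 = 2.8, k5 = 0.0055 s⁻¹, Ea5 = 92.0 kJ mol⁻¹, ΔH5 = 60.0 kJ mol⁻¹)
    (constants at 80 °C)

| flask | Q | temperature | time | remark |
|---|---|---|---|---|
| delta | 0.091 M | 80 °C | 80 s |  |
| zeta | 0.091 M |  | 80 s | at 65 °C until 40 s, from then on at 80 °C |
| eta | 0.091 M | 65 °C | 80 s |  |

- a species is counted by the Q in it: one Q.L counts as two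
- constants are those at 80 °C; use the activation energies and enthalpies for any other temperature

- the flask that comes out highest in amount of L, in percent of the Q charged, or "all alike" when all lie within 1.5 percentage points (delta / zeta / eta / all alike)
- L at the end, in percent of the Q charged, delta
- L at the end, in percent of the Q charged, zeta
- L at the end, in percent of the Q charged, eta

Begin by asking why these two times. At 80 °C, Q lives 14.3 s and G 1.25 s, both shorter than Z's life , so material gathers as Z and Z → L is the rate-limiting step. Cooling keeps that order. At 65 °C the constant of Z → L falls to 0.00462 s⁻¹, so Z lives 216 s while Q lives 55.6 s. Watch Z first, and Q as well, whose life at 65 °C is still shorter than the 80 s of the run by no wide margin.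

Now count turnovers: the time spent at each temperature divided by the life of Z at that temperature, summed over the run. Flask delta gets 1.60. Flask zeta gets 0.985, most of it after the change. Flask eta gets 0.370. My reckoning stops there: it gives the order delta, zeta, eta, and no percentages.

The forecast names delta, with 51%, 37% and 11.5% for delta, zeta and eta: “The slow Z → L step limits all three flasks”.

The simulation gives delta highest, at 51.6%, then 38.1% for zeta and 11.5% for eta, so the forecast stands.

Remove the effect of temperature on Z → L and the gap between delta and eta shrinks from 40 percentage points to 8.4 points; remove it on Q → G instead and 11 points remains, so each is a part of the gap, and the first is what 1.60 against 0.370 turnovers counts. The largest single effect on L in flask eta is the time given: left ten times as long, flask eta goes from 11.5% to 52.2%. Keep the clock exact, since L in delta has moved 5 points by 65.5 s or 202 s, and a forecast of 51% would fail there. Leave eta until 5.0 min and it counts 1.39 turnovers, between zeta's 0.985 and delta's 1.60 , so expect L between 38.1% and 51.6%. That flask gives 48.2%.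

(The numbers of this flask belong to no real substance, and the outcome is calculated.)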